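**Retrosynthetic overview**
1. The C5 carbinol is the only stereocentre. It is set last, by enantioselective transfer hydrogenation of the C5 ketone of the bicyclic 4,5-dione.
2. The carbocycle (C4a, C5, C6, C7, C8, C8a) is closed second, at C6–C7. A monocyclic 3-acetyl-2-methyl-4-pyranone takes up one CH2 unit (C7) at its C8 methyl group, and the C6 enolate then closes onto C7 (formal [5+1] annulation in one flask).
3. Enabling feature: the C4a=C8a double bond of the pyranone ring holds C5 and C8 cis and relays C4=O to both. C8–H is therefore vinylogously acidic, C7 of the derived 2-vinyl group is a δ-acceptor carbon, and C6=C5(O–)–C4a=C8a–C8=C7 is a hexatriene poised to close. C5 and C8a are 1,5-related oxygenated carbons.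
4. The pyranone ring is formed first. Pentane-2,4-dione (source of C6, C5, C4a, C8a and C8) is C-acylated with a C20 enynoyl chloride, and O1 closes onto C2 in the 6-endo-dig mode.
5. The side chain with its Z-alkene comes from (Z)-hexadec-11-en-1-ol, extended by a C3 propyne unit and CO2.

Key step: step 6

Remark: the locants of the target (O1, C2, C3, C4, C4a, C5 to C8, C8a) are used for the same atoms in all precursors. (Z)-Hexadec-11-en-1-ol is taken as a commercial, geometrically pure alcohol.

Step 1
Reactants: 1 (Z)-hexadec-11-en-1-ol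
Product: 2 (Z)-16-bromohexadec-5-ene
Conditions: CBr4, PPh3, CH2Cl2, 0 °C to rt
Reagents that add atoms: carbon tetrabromide, BrC(Br)(Br)Br
Why: The Appel reaction converts the primary alcohol into the bromide under neutral conditions that leave the Z-alkene untouched.

Step 2
Reactants: 2 (Z)-16-bromohexadec-5-ene; 3 1-(trimethylsilyl)propyne
Product: 5 trimethyl[(Z)-nonadec-14-en-1-yn-1-yl]silane, via lithiated silylpropyne 4 (not isolated)
Conditions: 3, n-BuLi, THF, −78 °C; then 2, DMPU, −78 °C to rt
Reagents that add atoms: none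
Why: Propargylic lithiation followed by SN2 alkylation with the primary bromide adds the C3 unit, and the silyl cap blocks the acetylenic terminus and disfavours allene formation.

Step 3
Reactants: 5 trimethyl[(Z)-nonadec-14-en-1-yn-1-yl]silane
Product: 6 (Z)-nonadec-14-en-1-yne
Conditions: K2CO3 (cat.), MeOH/THF, rt
Reagents that add atoms: none
Why: Base-catalysed methanolysis (protodesilylation) of an alkynylsilane is selective for the C(sp)–Si bond and touches nothing else in the molecule.

Step 4
Reactants: 6 (Z)-nonadec-14-en-1-yne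
Product: 8 (Z)-icos-15-en-2-ynoic acid, via lithium acetylide 7 (not isolated)
Conditions: n-BuLi, THF, −78 °C; CO2; aq HCl
Reagents that add atoms: carbon dioxide, O=C=O
Why: Carboxylation of a lithium acetylide installs the future C4 carbon, and only the terminal alkyne C–H is acidic enough to be metalated.

Step 5
Reactants: 8 (Z)-icos-15-en-2-ynoic acid; 9 pentane-2,4-dione
Product: 12 3-acetyl-6-[(Z)-heptadec-12-en-1-yl]-2-methyl-4H-pyran-4-one, via ynoyl chloride 10 (not isolated), via triacylmethane 11 (not isolated)
Conditions: (COCl)2, DMF (cat.), CH2Cl2, 0 °C to rt, evaporate; 9, MgCl2, pyridine, CH2Cl2, 0 °C to rt; aq HCl; then Et3N (cat.), MeCN, 50 °C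
Reagents that add atoms: none
Why: Magnesium-enolate C-acylation of the symmetric β-diketone gives the triacylmethane, whose enol oxygen adds to the ynone β-carbon (6-endo-dig oxa-Michael addition); because the two acetyl groups of 9 are equivalent only one pyranone can form, and it already holds C6, C5, C4a, C8a and C8.

Step 6
Reactants: 12 3-acetyl-6-[(Z)-heptadec-12-en-1-yl]-2-methyl-4H-pyran-4-one
Product: 16 2-[(Z)-heptadec-12-en-1-yl]-7,8-dihydro-4H-chromene-4,5(6H)-dione, via Mannich base 13 (not isolated), via ammonium iodide 14 (not isolated), via vinylpyranone 15 (not isolated)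
Conditions: LiN(SiMe3)2, THF, −78 to −20 °C; [CH2=NMe2]I, −78 °C to rt; MeI, rt; then LiN(SiMe3)2 (excess), THF (dilute), −78 to 0 °C; aq NH4Cl
Reagents that add atoms: N,N-dimethylmethyleneiminium iodide (Eschenmoser's salt), C=[N+](C)C.[I-]
Why: Under equilibrating conditions LiN(SiMe3)2 removes the most acidic proton, that of the C8 methyl group (vinylogous to C4=O and C5=O through C4a=C8a), and the dienolate is aminomethylated at C8 (vinylogous Mannich reaction), which brings in C7. Exhaustive methylation and E1cB (Hofmann-type) loss of NMe3 unveil the 2-vinylpyranone 15, a cross-conjugated dienone whose terminal carbon C7 is the δ-acceptor position of C4=O. The second portion of base forms the C6 lithium enolate of the acetyl group, chelated between the C5 and C4 oxygens so that C6 is turned toward C7, and the C6–C7 bond forms by intramolecular 1,6-Michael addition, equally read as disrotatory 6π electrocyclisation of the 1-oxidohexatriene C6=C5(O–)–C4a=C8a–C8=C7; the closest known types are the Mannich-methiodide variant of the Robinson annulation and the electrocyclisation of 2,3-divinylchromones. The carbocycle closes in the 6-endo-trig mode, and protonation of the resulting dienolate at C8 on work-up restores the pyranone. No stereocentre is formed. The step needs C8 over C6 in the first C–C bond (secured by the acidity gap), C- over O-attack in the closure (O-closure to the cyclic enol ether is reversible, the C–C bond is the thermodynamic sink) and intra- over intermolecular addition (full enolisation at low temperature and high dilution leave no neutral acceptor beside a nucleophile), while the isolated Z-alkene is a spectator.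

Step 7
Reactants: 16 2-[(Z)-heptadec-12-en-1-yl]-7,8-dihydro-4H-chromene-4,5(6H)-dione
Product: 17 (5S)-2-[(Z)-heptadec-12-en-1-yl]-5-hydroxy-5,6,7,8-tetrahydro-4H-chromen-4-one
Conditions: RuCl[(S,S)-TsDPEN](p-cymene) (cat.), HCO2H/Et3N (5:2), CH2Cl2, rt
Reagents that add atoms: none
Why: Noyori–Ikariya asymmetric transfer hydrogenation treats the C5 carbonyl as a 1-tetralone-type ketone (flat pyranone π-system against CH2), so the (S,S)-catalyst should deliver hydride to its Re face and set (5S), while the C4 pyranone carbonyl (a doubly vinylogous ester) and the isolated Z-alkene are not reduced.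

**Compound list**
1 | (Z)-hexadec-11-en-1-ol | CCCC/C=C\CCCCCCCCCCO | starting material
2 | (Z)-16-bromohexadec-5-ene | CCCC/C=C\CCCCCCCCCCBr | intermediate
3 | 1-(trimethylsilyl)propyne | CC#C[Si](C)(C)C | starting material
4 | 3-lithio-1-(trimethylsilyl)propyne | [Li]CC#C[Si](C)(C)C | intermediate
5 | trimethyl[(Z)-nonadec-14-en-1-yn-1-yl]silane | CCCC/C=C\CCCCCCCCCCCC#C[Si](C)(C)C | intermediate
6 | (Z)-nonadec-14-en-1-yne | CCCC/C=C\CCCCCCCCCCCC#C | intermediate
7 | lithium (Z)-nonadec-14-en-1-yn-1-ide | CCCC/C=C\CCCCCCCCCCCC#C[Li] | intermediate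
8 | (Z)-icos-15-en-2-ynoic acid | CCCC/C=C\CCCCCCCCCCCC#CC(=O)O | intermediate
9 | pentane-2,4-dione | CC(=O)CC(C)=O | starting material
10 | (Z)-icos-15-en-2-ynoyl chloride | CCCC/C=C\CCCCCCCCCCCC#CC(=O)Cl | intermediate
11 | (Z)-3-acetyltricos-18-en-5-yne-2,4-dione | CCCC/C=C\CCCCCCCCCCCC#CC(=O)C(C(C)=O)C(C)=O | intermediate
12 | 3-acetyl-6-[(Z)-heptadec-12-en-1-yl]-2-methyl-4H-pyran-4-one | CCCC/C=C\CCCCCCCCCCCc1cc(=O)c(C(C)=O)c(C)o1 | intermediate
13 | 3-acetyl-2-[2-(dimethylamino)ethyl]-6-[(Z)-heptadec-12-en-1-yl]-4H-pyran-4-one | CCCC/C=C\CCCCCCCCCCCc1cc(=O)c(C(C)=O)c(CCN(C)C)o1 | intermediate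
14 | 2-{3-acetyl-6-[(Z)-heptadec-12-en-1-yl]-4-oxo-4H-pyran-2-yl}-N,N,N-trimethylethan-1-aminium iodide | CCCC/C=C\CCCCCCCCCCCc1cc(=O)c(C(C)=O)c(CC[N+](C)(C)C)o1.[I-] | intermediate
15 | 3-acetyl-2-ethenyl-6-[(Z)-heptadec-12-en-1-yl]-4H-pyran-4-one | CCCC/C=C\CCCCCCCCCCCc1cc(=O)c(C(C)=O)c(C=C)o1 | intermediate
16 | 2-[(Z)-heptadec-12-en-1-yl]-7,8-dihydro-4H-chromene-4,5(6H)-dione | CCCC/C=C\CCCCCCCCCCCc1cc(=O)c2c(o1)CCCC2=O | intermediate
17 | (5S)-2-[(Z)-heptadec-12-en-1-yl]-5-hydroxy-5,6,7,8-tetrahydro-4H-chromen-4-one | CCCC/C=C\CCCCCCCCCCCc1cc(=O)c2c(o1)CCC[C@@H]2O | target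

Total step count: 7. Longest linear sequence: 7 steps (from 1 to 17).

**Steps most likely to fail**

Step 6. Intermolecular conjugate addition and oligomerisation of the vinylpyranone may outrun the closure, or aminomethylation may occur at C6 in place of C8.
- The fallback sets out from 14 and comes back at 16. It replaces the anionic closure by a neutral pericyclic one.
- 14 is now isolated by filtration and treated with aq NaHCO3/CH2Cl2 to give 15, which is isolated.
- Enolisation with LiN(SiMe3)2 in the presence of TBSCl (THF, −78 °C, internal quench) gives the silyl enol ether 3-[1-(tert-butyldimethylsilyloxy)ethenyl]-2-ethenyl-6-[(Z)-heptadec-12-en-1-yl]-4H-pyran-4-one F1.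
- Heating F1 in toluene should bring about thermal 6π electrocyclisation, which forms C6–C7, followed by a suprafacial 1,5-hydrogen shift from C6 to C8. The product is the silyl dienol ether 5-(tert-butyldimethylsilyloxy)-2-[(Z)-heptadec-12-en-1-yl]-7,8-dihydro-4H-chromen-4-one F2.
- HF·pyridine in THF then releases 16.

Step 5. Conjugate addition of the magnesium enolate, pyridine or chloride to the ynoyl chloride, O-acylation, or 5-exo closure may compete with C-acylation and 6-endo closure.
- The fallback sets out from 2 and comes back at 12. It bypasses steps 2 to 5 and uses an acylketene in place of an ynone.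
- The dianion of tert-butyl acetoacetate (NaH, then n-BuLi, THF, 0 °C) is alkylated at its terminal carbon by 2 to give tert-butyl (Z)-3-oxoicos-15-enoate F3.
- Heating F3 in xylene with an excess of 9 expels tert-butanol.
- The acylketene (Z)-3-oxoicosa-1,15-dien-1-one F4 is intercepted by the enol of 9 in a hetero-Diels–Alder reaction, and loss of water from the hemiketal gives 12.

Step 7. Hydride transfer may be sluggish because the C5 carbonyl has vinylogous ester character, or facial selectivity may be poor.
- The fallback sets out from 16 and comes back at 17. It replaces asymmetric catalysis by resolution.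
- Luche reduction (NaBH4, CeCl3·7H2O, MeOH, −20 °C) gives the racemic alcohol 2-[(Z)-heptadec-12-en-1-yl]-5-hydroxy-5,6,7,8-tetrahydro-4H-chromen-4-one F5.
- Candida antarctica lipase B with vinyl acetate in tert-butyl methyl ether should acetylate the (R)-enantiomer faster, as it does for 1-tetralol. This gives the acetate (5R)-2-[(Z)-heptadec-12-en-1-yl]-4-oxo-5,6,7,8-tetrahydro-4H-chromen-5-yl acetate F6 and leaves 17, which is separated by chromatography.

**Further compounds**
F1 | step 6 | 3-[1-(tert-butyldimethylsilyloxy)ethenyl]-2-ethenyl-6-[(Z)-heptadec-12-en-1-yl]-4H-pyran-4-one | CCCC/C=C\CCCCCCCCCCCc1cc(=O)c(C(=C)O[Si](C)(C)C(C)(C)C)c(C=C)o1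
F2 | step 6 | 5-(tert-butyldimethylsilyloxy)-2-[(Z)-heptadec-12-en-1-yl]-7,8-dihydro-4H-chromen-4-one | CCCC/C=C\CCCCCCCCCCCc1cc(=O)c2c(o1)CCC=C2O[Si](C)(C)C(C)(C)C
F3 | step 5 | tert-butyl (Z)-3-oxoicos-15-enoate | CCCC/C=C\CCCCCCCCCCCC(=O)CC(=O)OC(C)(C)C
F4 | step 5 | (Z)-3-oxoicosa-1,15-dien-1-one | CCCC/C=C\CCCCCCCCCCCC(=O)C=C=O
F5 | step 7 | racemic 2-[(Z)-heptadec-12-en-1-yl]-5-hydroxy-5,6,7,8-tetrahydro-4H-chromen-4-one | CCCC/C=C\CCCCCCCCCCCc1cc(=O)c2c(o1)CCCC2O
F6 | step 7 | (5R)-2-[(Z)-heptadec-12-en-1-yl]-4-oxo-5,6,7,8-tetrahydro-4H-chromen-5-yl acetate | CCCC/C=C\CCCCCCCCCCCc1cc(=O)c2c(o1)CCC[C@H]2OC(C)=O
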